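Ring B is cut at C5–C10 and C8–C9 together. Read as the Δ6 silyl enol ether of the C7 ketone it is a Diels–Alder cyclohexene: diene C5=C6–C7(OSiEt3)=C8, dienophile C9=C10, a tetrasubstituted exocyclic enol ether that already carries the 9,13-ether oxygen and the C20 methyl, and tether C1–C4 (ring A). One intramolecular cycloaddition of this acyclic triene closes rings A and B and sets C5, C9 and C10 (C8 provisionally). The dienophile is a chiral-pool spiro-bis-oxolane whose C14 silyloxy group, later eliminated to the dihydrofuran, directs the π-face. C8 is then equilibrated and the 6β-acetate installed by an enol acetate epoxide rearrangement.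

Key step: step 11

Remark: labdane numbering (C1–C20) is used for all intermediates, and (3R,4R)-tetrahydrofuran-3,4-diol (1,4-anhydro-D-threitol) is taken as a purchasable chiral-pool compound.

Step 1
Reactants: 1 (3R,4R)-tetrahydrofuran-3,4-diol
Product: 2 (3R,4R)-4-(tert-butyldimethylsilyloxy)tetrahydrofuran-3-ol
Conditions: NaH (1.0 equiv), THF, 0 °C; then t-BuMe2SiCl (1.0 equiv), 0 → 23 °C
Reagents that add atoms: tert-butyldimethylsilyl chloride, CC(C)(C)[Si](C)(C)Cl
Why: Deprotonation of one of the two homotopic hydroxyls of the C2-symmetric diol and O-silylation of the mono-alkoxide (silyl ether formation) should give a single mono-ether without touching a stereocenter.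

Step 2
Reactants: 2 (3R,4R)-4-(tert-butyldimethylsilyloxy)tetrahydrofuran-3-ol
Product: 3 (4R)-4-(tert-butyldimethylsilyloxy)dihydrofuran-3(2H)-one
Conditions: Dess–Martin periodinane, CH2Cl2, 0 → 23 °C
Reagents that add atoms: none
Why: Dess–Martin oxidation of the secondary alcohol under non-basic conditions should give the ketone without epimerising the adjacent silyloxy-bearing carbon (the future C14).

Step 3
Reactants: 3 (4R)-4-(tert-butyldimethylsilyloxy)dihydrofuran-3(2H)-one; 4 (4-bromobut-1-yn-1-yl)trimethylsilane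
Product: 7 (3S,4R)-3-(but-3-yn-1-yl)-4-(tert-butyldimethylsilyloxy)tetrahydrofuran-3-ol, via Grignard reagent 5 (not isolated), via silylalkynyl carbinol 6 (not isolated)
Conditions: Mg, THF, 23 → 40 °C; then 3, THF, −78 → 0 °C; then MeOH, K2CO3, 23 °C
Reagents that add atoms: none
Why: Grignard addition to the ketone should occur on the face anti to the neighbouring silyloxy group (Felkin–Anh and steric control on the five-membered ring), which sets C13 with its hydroxyl cis to the silyloxy group, and K2CO3/MeOH then cleaves the alkynyl C–Si bond (protodesilylation).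

Step 4
Reactants: 8 isobutyronitrile; 9 1,3-dibromopropane
Product: 10 5-bromo-2,2-dimethylpentanenitrile
Conditions: LiN(i-Pr)2, THF, −78 °C; then 9 (3 equiv), −78 → 23 °C
Reagents that add atoms: none
Why: α-Alkylation of the lithiated nitrile with an excess of the dibromide (nucleophilic substitution at a primary carbon) should give the mono-alkylation product, and no stereocenter is formed.

Step 5
Reactants: 7 (3S,4R)-3-(but-3-yn-1-yl)-4-(tert-butyldimethylsilyloxy)tetrahydrofuran-3-ol; 10 5-bromo-2,2-dimethylpentanenitrile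
Product: 11 9-[(3S,4R)-4-(tert-butyldimethylsilyloxy)-3-hydroxytetrahydrofuran-3-yl]-2,2-dimethylnon-6-ynenitrile
Conditions: n-BuLi (2.0 equiv), THF, −78 → 0 °C; then 10, DMPU, 0 → 23 °C
Reagents that add atoms: none
Why: After double deprotonation the acetylide carbon, far more nucleophilic than the tertiary alkoxide, should be alkylated by the primary bromide (acetylide alkylation), the neopentyl-type nitrile being too hindered to compete.

Step 6
Reactants: 11 9-[(3S,4R)-4-(tert-butyldimethylsilyloxy)-3-hydroxytetrahydrofuran-3-yl]-2,2-dimethylnon-6-ynenitrile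
Product: 13 9-[(3S,4R)-4-(tert-butyldimethylsilyloxy)-3-hydroxytetrahydrofuran-3-yl]-2,2-dimethylnon-6-ynal, via aldimine 12 (not isolated)
Conditions: i-Bu2AlH (2.2 equiv), PhMe, −78 °C; then aq. tartaric acid, 0 °C
Reagents that add atoms: water, O
Why: A single hydride transfer to the nitrile stops at the aldimine stage (held as its aluminium derivative), and hydrolysis on work-up should give the aldehyde (nitrile-to-aldehyde reduction).

Step 7
Reactants: 13 9-[(3S,4R)-4-(tert-butyldimethylsilyloxy)-3-hydroxytetrahydrofuran-3-yl]-2,2-dimethylnon-6-ynal; 14 diethyl (2-oxobutyl)phosphonate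
Product: 15 (E)-13-[(3S,4R)-4-(tert-butyldimethylsilyloxy)-3-hydroxytetrahydrofuran-3-yl]-6,6-dimethyltridec-4-en-10-yn-3-one
Conditions: LiCl, DBU, MeCN, 23 °C
Reagents that add atoms: none
Why: Horner–Wadsworth–Emmons olefination of the non-enolisable aldehyde with the stabilised β-ketophosphonate should give the E-enone (C5=C6) selectively.

Step 8
Reactants: 15 (E)-13-[(3S,4R)-4-(tert-butyldimethylsilyloxy)-3-hydroxytetrahydrofuran-3-yl]-6,6-dimethyltridec-4-en-10-yn-3-one
Product: 16 (4E)-10-iodo-6,6-dimethyl-10-[(2E,5S,9R)-9-(tert-butyldimethylsilyloxy)-1,7-dioxaspiro[4.4]nonan-2-ylidene]dec-4-en-3-one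
Conditions: N-iodosuccinimide (1.05 equiv), NaHCO3, CH2Cl2, 0 °C, dark
Reagents that add atoms: N-iodosuccinimide, O=C1CCC(=O)N1I
Why: Iodoetherification should proceed by 5-exo-dig attack of the tertiary hydroxyl on the iodonium-activated alkyne with anti addition, so that iodine ends trans to the ring oxygen and the C1 chain cis to it.

Step 9
Reactants: 16 (4E)-10-iodo-6,6-dimethyl-10-[(2E,5S,9R)-9-(tert-butyldimethylsilyloxy)-1,7-dioxaspiro[4.4]nonan-2-ylidene]dec-4-en-3-one
Product: 17 (4E)-6,6-dimethyl-10-[(2Z,5S,9R)-9-(tert-butyldimethylsilyloxy)-1,7-dioxaspiro[4.4]nonan-2-ylidene]undec-4-en-3-one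
Conditions: MeZnCl (2 equiv), Pd(PPh3)4 (5 mol %), THF, 23 → 40 °C
Reagents that add atoms: methylzinc chloride, C[Zn]Cl
Why: Negishi cross-coupling should replace iodine by the C20 methyl with retention of alkene geometry, giving the stereodefined tetrasubstituted enol ether, while the organozinc reagent does not add to the enone.

Step 10
Reactants: 17 (4E)-6,6-dimethyl-10-[(2Z,5S,9R)-9-(tert-butyldimethylsilyloxy)-1,7-dioxaspiro[4.4]nonan-2-ylidene]undec-4-en-3-one
Product: 18 triethyl{[(2Z,4E)-6,6-dimethyl-10-[(2Z,5S,9R)-9-(tert-butyldimethylsilyloxy)-1,7-dioxaspiro[4.4]nonan-2-ylidene]undeca-2,4-dien-3-yl]oxy}silane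
Conditions: KN(SiMe3)2, Et3SiCl, THF, −78 °C (internal quench)
Reagents that add atoms: chlorotriethylsilane, CC[Si](Cl)(CC)CC
Why: Kinetic deprotonation of the enone at C8 (C4 is quaternary, so no γ-deprotonation) and O-silylation of the cross-conjugated enolate should give the 2-silyloxydiene, mainly as the Z enol ether (silyl enol ether formation).

Step 11
Reactants: 18 triethyl{[(2Z,4E)-6,6-dimethyl-10-[(2Z,5S,9R)-9-(tert-butyldimethylsilyloxy)-1,7-dioxaspiro[4.4]nonan-2-ylidene]undeca-2,4-dien-3-yl]oxy}silane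
Product: 19 Diels–Alder adduct (13S,14R)-14-(tert-butyldimethylsilyloxy)-9α,13:15,16-diepoxy-7-(triethylsilyloxy)-8-epi-labd-6-ene
Conditions: 13 kbar, CH2Cl2, 2,6-di-tert-butyl-4-methylpyridine (5 mol %), 60 °C, 48 h
Reagents that add atoms: none
Why: A concerted, suprafacial [4+2] cycloaddition of the 2-silyloxydiene C5=C6–C7=C8 to the tethered enol ether C9=C10 forms C5–C10 and C8–C9 at once, with pressure (large negative activation volume) compensating for the electron-rich, tetrasubstituted dienophile. The closest known reaction type is the thermal or high-pressure type 1 intramolecular Diels–Alder reaction of unactivated 1,7,9-decatrienes to decalins. Ring A closes through the four-carbon tether C1–C4 and ring B through the two new bonds, both as six-membered rings of one [4+2] event. C5 and C10 should become trans (H5 anti to the C20 methyl) from the E-alkene C5=C6 and a chair-like tether with the C20 methyl endo; C9 follows from the Z enol ether geometry (tether cis to the ring oxygen, so oxygen ends α and trans to C20); C8 follows from the Z silyl enol ether (methyl β, corrected in step 12); the absolute sense follows from addition to the enol ether face anti to the C14 silyloxy group, which places C8 cis to C16 on the oxolane ring. The step needs trans over cis ring fusion and one π-face, which the gem-dimethyl tether with its E-diene and the bulky C14 substituent on the rigid spirocycle are expected to secure, and no regiochemical alternative exists because the tether fixes the pairing of the termini.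

Step 12
Reactants: 19 Diels–Alder adduct (13S,14R)-14-(tert-butyldimethylsilyloxy)-9α,13:15,16-diepoxy-7-(triethylsilyloxy)-8-epi-labd-6-ene
Product: 21 (13S,14R)-14-(tert-butyldimethylsilyloxy)-9α,13:15,16-diepoxylabdan-7-one, via 8-epi ketone 20 (not isolated)
Conditions: K2CO3, MeOH, 0 → 23 °C
Reagents that add atoms: none
Why: Methanolysis of the triethylsilyl enol ether releases the C7 ketone, and base-mediated enolisation toward C8 should move the axial 8β-methyl (1,3-diaxial to the C20 methyl) to the equatorial 8α-position (thermodynamic epimerisation), which sets C8.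

Step 13
Reactants: 21 (13S,14R)-14-(tert-butyldimethylsilyloxy)-9α,13:15,16-diepoxylabdan-7-one
Product: 22 (13S,14R)-7-acetoxy-14-(tert-butyldimethylsilyloxy)-9α,13:15,16-diepoxylabd-6-ene
Conditions: LiN(i-Pr)2, THF, −78 °C; then Ac2O, −78 → 0 °C
Reagents that add atoms: acetic anhydride, CC(=O)OC(C)=O
Why: Kinetic deprotonation should occur at the C6 methylene in preference to the C8 methine, and O-acylation of the enolate gives the Δ6 enol acetate (enol ester formation), an enolate on this side being unable to expel the C9 oxygen.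

Step 14
Reactants: 22 (13S,14R)-7-acetoxy-14-(tert-butyldimethylsilyloxy)-9α,13:15,16-diepoxylabd-6-ene
Product: 24 (13S,14R)-6β-acetoxy-14-(tert-butyldimethylsilyloxy)-9α,13:15,16-diepoxylabdan-7-one, via epoxy acetate 23 (not isolated)
Conditions: dimethyldioxirane, acetone/CH2Cl2, −20 °C; evaporate; PhMe, 120 °C (base-washed glass)
Reagents that add atoms: dimethyldioxirane, CC1(C)OO1
Why: Epoxidation should occur from the α-face, anti to the axial C19 and C20 methyls, and the thermal enol ester epoxide rearrangement is an intramolecular 1,2-acyloxy shift from C7 to C6 with inversion at C6, which delivers the axial 6β-acetate and the C7 ketone.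

Step 15
Reactants: 24 (13S,14R)-6β-acetoxy-14-(tert-butyldimethylsilyloxy)-9α,13:15,16-diepoxylabdan-7-one
Product: 25 (13S,14R)-6β-acetoxy-14-hydroxy-9α,13:15,16-diepoxylabdan-7-one
Conditions: HF·pyridine, pyridine/THF, 0 → 23 °C
Reagents that add atoms: none
Why: Fluoride-driven cleavage of the silyl ether (desilylation) under buffered, weakly acidic conditions should leave the epimerisable α-acetoxy ketone and the β-alkoxy ketone untouched.

Step 16
Reactants: 25 (13S,14R)-6β-acetoxy-14-hydroxy-9α,13:15,16-diepoxylabdan-7-one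
Product: 26 (5S,6S,8S,9R,10S,13R)-6-acetoxy-9,13:15,16-diepoxylabd-14-en-7-one (CNP0224709.1)
Conditions: Burgess reagent (methyl N-(triethylammoniumsulfonyl)carbamate), Et3N (0.2 equiv), PhMe, 70 °C
Reagents that add atoms: none
Why: Burgess dehydration proceeds by syn elimination of the sulfamate ester, and since C13 is quaternary only a C15 hydrogen is available, so the C14=C15 enol ether should form regiospecifically under neutral conditions.

Compound list
1 | (3R,4R)-tetrahydrofuran-3,4-diol | O[C@@H]1COC[C@H]1O | starting material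
2 | (3R,4R)-4-(tert-butyldimethylsilyloxy)tetrahydrofuran-3-ol | O[C@@H]1COC[C@H]1O[Si](C)(C)C(C)(C)C | intermediate
3 | (4R)-4-(tert-butyldimethylsilyloxy)dihydrofuran-3(2H)-one | O=C1[C@H](O[Si](C)(C)C(C)(C)C)COC1 | intermediate
4 | (4-bromobut-1-yn-1-yl)trimethylsilane | C[Si](C)(C)C#CCCBr | starting material
5 | [4-(trimethylsilyl)but-3-yn-1-yl]magnesium bromide (not isolated) | C[Si](C)(C)C#CCC[Mg]Br | intermediate
6 | (3S,4R)-4-(tert-butyldimethylsilyloxy)-3-[4-(trimethylsilyl)but-3-yn-1-yl]tetrahydrofuran-3-ol (not isolated) | C[Si](C)(C)C#CCC[C@]1([C@H](O[Si](C)(C)C(C)(C)C)COC1)O | intermediate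
7 | (3S,4R)-3-(but-3-yn-1-yl)-4-(tert-butyldimethylsilyloxy)tetrahydrofuran-3-ol (hydroxyl cis to silyloxy) | C#CCC[C@]1([C@H](O[Si](C)(C)C(C)(C)C)COC1)O | intermediate
8 | isobutyronitrile | CC(C)C#N | starting material
9 | 1,3-dibromopropane | BrCCCBr | starting material
10 | 5-bromo-2,2-dimethylpentanenitrile | N#CC(C)(C)CCCBr | intermediate
11 | 9-[(3S,4R)-4-(tert-butyldimethylsilyloxy)-3-hydroxytetrahydrofuran-3-yl]-2,2-dimethylnon-6-ynenitrile | N#CC(C)(C)CCCC#CCC[C@]1([C@H](O[Si](C)(C)C(C)(C)C)COC1)O | intermediate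
12 | aldimine of aldehyde 13 (not isolated) | N=CC(C)(C)CCCC#CCC[C@]1([C@H](O[Si](C)(C)C(C)(C)C)COC1)O | intermediate
13 | 9-[(3S,4R)-4-(tert-butyldimethylsilyloxy)-3-hydroxytetrahydrofuran-3-yl]-2,2-dimethylnon-6-ynal | O=CC(C)(C)CCCC#CCC[C@]1([C@H](O[Si](C)(C)C(C)(C)C)COC1)O | intermediate
14 | diethyl (2-oxobutyl)phosphonate | CCC(=O)CP(=O)(OCC)OCC | starting material
15 | (E)-13-[(3S,4R)-4-(tert-butyldimethylsilyloxy)-3-hydroxytetrahydrofuran-3-yl]-6,6-dimethyltridec-4-en-10-yn-3-one | CCC(=O)/C=C/C(C)(C)CCCC#CCC[C@]1([C@H](O[Si](C)(C)C(C)(C)C)COC1)O | intermediate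
16 | (4E)-10-iodo-6,6-dimethyl-10-[(2E,5S,9R)-9-(tert-butyldimethylsilyloxy)-1,7-dioxaspiro[4.4]nonan-2-ylidene]dec-4-en-3-one (iodine trans to ring oxygen) | CCC(=O)/C=C/C(C)(C)CCC/C(I)=C1/CC[C@]2([C@H](O[Si](C)(C)C(C)(C)C)COC2)O1 | intermediate
17 | (4E)-6,6-dimethyl-10-[(2Z,5S,9R)-9-(tert-butyldimethylsilyloxy)-1,7-dioxaspiro[4.4]nonan-2-ylidene]undec-4-en-3-one (C1 chain cis to ring oxygen) | CCC(=O)/C=C/C(C)(C)CCC/C(C)=C1/CC[C@]2([C@H](O[Si](C)(C)C(C)(C)C)COC2)O1 | intermediate
18 | triethyl{[(2Z,4E)-6,6-dimethyl-10-[(2Z,5S,9R)-9-(tert-butyldimethylsilyloxy)-1,7-dioxaspiro[4.4]nonan-2-ylidene]undeca-2,4-dien-3-yl]oxy}silane | C/C=C(O[Si](CC)(CC)CC)/C=C/C(C)(C)CCC/C(C)=C1/CC[C@]2([C@H](O[Si](C)(C)C(C)(C)C)COC2)O1 | intermediate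
19 | Diels–Alder adduct (13S,14R)-14-(tert-butyldimethylsilyloxy)-9α,13:15,16-diepoxy-7-(triethylsilyloxy)-8-epi-labd-6-ene (5α-H, 8β-methyl, 10β-methyl) | C1=C(O[Si](CC)(CC)CC)[C@H](C)[C@]2(CC[C@]3([C@H](O[Si](C)(C)C(C)(C)C)COC3)O2)[C@@]2(C)CCCC(C)(C)[C@H]12 | intermediate
20 | (13S,14R)-14-(tert-butyldimethylsilyloxy)-9α,13:15,16-diepoxy-8-epi-labdan-7-one (8β-methyl; not isolated) | C1C(=O)[C@H](C)[C@]2(CC[C@]3([C@H](O[Si](C)(C)C(C)(C)C)COC3)O2)[C@@]2(C)CCCC(C)(C)[C@H]12 | intermediate
21 | (13S,14R)-14-(tert-butyldimethylsilyloxy)-9α,13:15,16-diepoxylabdan-7-one (8α-methyl) | C1C(=O)[C@@H](C)[C@]2(CC[C@]3([C@H](O[Si](C)(C)C(C)(C)C)COC3)O2)[C@@]2(C)CCCC(C)(C)[C@H]12 | intermediate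
22 | (13S,14R)-7-acetoxy-14-(tert-butyldimethylsilyloxy)-9α,13:15,16-diepoxylabd-6-ene | C1=C(OC(C)=O)[C@@H](C)[C@]2(CC[C@]3([C@H](O[Si](C)(C)C(C)(C)C)COC3)O2)[C@@]2(C)CCCC(C)(C)[C@H]12 | intermediate
23 | (13S,14R)-7β-acetoxy-14-(tert-butyldimethylsilyloxy)-6α,7α:9α,13:15,16-triepoxylabdane (not isolated) | [C@H]1(O2)[C@]2(OC(C)=O)[C@@H](C)[C@]3(CC[C@]4([C@H](O[Si](C)(C)C(C)(C)C)COC4)O3)[C@@]3(C)CCCC(C)(C)[C@H]13 | intermediate
24 | (13S,14R)-6β-acetoxy-14-(tert-butyldimethylsilyloxy)-9α,13:15,16-diepoxylabdan-7-one | CC(=O)O[C@@H]1C(=O)[C@@H](C)[C@]2(CC[C@]3([C@H](O[Si](C)(C)C(C)(C)C)COC3)O2)[C@@]2(C)CCCC(C)(C)[C@H]12 | intermediate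
25 | (13S,14R)-6β-acetoxy-14-hydroxy-9α,13:15,16-diepoxylabdan-7-one | CC(=O)O[C@@H]1C(=O)[C@@H](C)[C@]2(CC[C@]3([C@H](O)COC3)O2)[C@@]2(C)CCCC(C)(C)[C@H]12 | intermediate
26 | (5S,6S,8S,9R,10S,13R)-6-acetoxy-9,13:15,16-diepoxylabd-14-en-7-one (CNP0224709.1) | CC(=O)O[C@@H]1C(=O)[C@@H](C)[C@]2(CC[C@]3(C=COC3)O2)[C@@]2(C)CCCC(C)(C)[C@H]12 | target

Total step count: 16. Longest linear sequence: 15 steps (1 to 26 through steps 1–3 and 5–16; step 4 supplies bromide 10).

Steps most likely to fail

Step 11. The cycloaddition may be too slow because both π-systems are electron-rich and the dienophile is tetrasubstituted. It may also close with cis ring fusion or on the wrong π-face, or the exocyclic enol ether may migrate into the ring before it reacts. The fallback sets out from enone 17 and comes back at ketone 21. The enone (oxadiene C5=C6–C7=O) and the enol ether are electronically matched for an intramolecular inverse-electron-demand hetero-Diels–Alder reaction (PhMe, 130 °C), which forms C5–C10 and O–C9 and should give the spiroketal dihydropyran F1. PPTS in MeOH opens the enol ketal to the keto methyl ketal F2 (mixture at C9). TMSOTf/i-Pr2NEt then forms the trimethylsilyl enol ether F3 in the flask and ionises the ketal, and a Mukaiyama aldol-type addition of C8 to the cyclic oxocarbenium ion closes ring B. K2CO3/MeOH equilibration at C8 gives 21.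

Step 14. The acyloxy shift may follow the acid-catalysed pathway with retention, or may fail to reach the doubly hindered β-face of C6, so that the 6α-epimer or a hydrolysed ketol results. The fallback sets out from ketone 21 and comes back at 24. LiN(i-Pr)2 followed by 2-(phenylsulfonyl)-3-phenyloxaziridine should give the 6α-hydroxy ketone F4 (oxidant from the open α-face), and Ac2O/DMAP the 6α-acetate F5. LiN(SiMe3)2 at −78 °C then enolises toward the acetoxy-bearing C6, and a hindered proton donor (2,6-di-tert-butylphenol) protonates C6 from the α-face. Kinetic protonation, not acyl migration, thus sets the 6β-acetate of 24.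

Step 16. The sulfamate ester at the hindered, β-oxygenated C14 may ionise or revert instead of undergoing syn elimination, and the acid-labile dihydrofuran may be hydrated or opened once formed. The fallback sets out from alcohol 25 and comes back at 26. O-Phenyl chlorothionoformate with pyridine and DMAP should give the phenyl thionocarbonate F6, and a thermal Chugaev-type syn elimination (o-dichlorobenzene, 170 °C), which needs neither acid nor base, gives 26.

Further compounds
F1 | step 11 | (13S,14R)-14-(tert-butyldimethylsilyloxy)-7,9:9,13:15,16-triepoxy-8,9-secolabd-6-ene (spiroketal dihydropyran; 5α-H, 10β-methyl) | C1=C(CC)O[C@]2(CC[C@]3([C@H](O[Si](C)(C)C(C)(C)C)COC3)O2)[C@@]2(C)CCCC(C)(C)[C@H]12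
F2 | step 11 | (13S,14R)-14-(tert-butyldimethylsilyloxy)-9-methoxy-9,13:15,16-diepoxy-8,9-secolabdan-7-one (mixture at C9) | CCC(=O)C[C@H]1C(C)(C)CCC[C@]1(C)C2(OC)CC[C@]3([C@H](O[Si](C)(C)C(C)(C)C)COC3)O2
F3 | step 11 | C7=C8 trimethylsilyl enol ether of F2 (alkene geometry and C9 not defined) | CC=C(O[Si](C)(C)C)C[C@H]1C(C)(C)CCC[C@]1(C)C2(OC)CC[C@]3([C@H](O[Si](C)(C)C(C)(C)C)COC3)O2
F4 | step 14 | (13S,14R)-14-(tert-butyldimethylsilyloxy)-6α-hydroxy-9α,13:15,16-diepoxylabdan-7-one | O[C@H]1C(=O)[C@@H](C)[C@]2(CC[C@]3([C@H](O[Si](C)(C)C(C)(C)C)COC3)O2)[C@@]2(C)CCCC(C)(C)[C@H]12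
F5 | step 14 | (13S,14R)-6α-acetoxy-14-(tert-butyldimethylsilyloxy)-9α,13:15,16-diepoxylabdan-7-one | CC(=O)O[C@H]1C(=O)[C@@H](C)[C@]2(CC[C@]3([C@H](O[Si](C)(C)C(C)(C)C)COC3)O2)[C@@]2(C)CCCC(C)(C)[C@H]12
F6 | step 16 | (13S,14R)-6β-acetoxy-14-(phenoxythiocarbonyloxy)-9α,13:15,16-diepoxylabdan-7-one | CC(=O)O[C@@H]1C(=O)[C@@H](C)[C@]2(CC[C@]3([C@H](OC(=S)Oc4ccccc4)COC3)O2)[C@@]2(C)CCCC(C)(C)[C@H]12
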